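**Two flasks.** Wednesday's flask repeats Sunday's with 0.39 mM of precatalyst in place of 0.30 mM. Neither flask starts with free catalyst, which appears as the precatalyst opens.

- Sunday's: substrate 20 mM; reagent 100 mM; precatalyst 0.30 mM; time 6.0 d
- Wednesday's: substrate 20 mM; reagent 100 mM; precatalyst 0.39 mM; time 6.0 d

    substrate + free catalyst → catalyst intermediate A (k1 = 75.6 L mol⁻¹ h⁻¹)
    reagent + catalyst intermediate A → catalyst intermediate B (k2 = 327 L mol⁻¹ h⁻¹)
    catalyst intermediate B → free catalyst + target (k3 = 18.6 h⁻¹)
    precatalyst → free catalyst (k4 = 0.0168 h⁻¹)
    target + free catalyst ⇌ isomer of the product + free catalyst, rate k5*[free catalyst]*[target] forward; the back reaction follows from the equilibrium constant (K5 = 2.0, k5 = 53.8 L mol⁻¹ h⁻¹)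

1. which of these there is most of at the end, counted by the substrate in it, Sunday's (target / isomer of the product / catalyst intermediate B / substrate)
2. which of these there is most of at the end, counted by the substrate in it, Wednesday's (target / isomer of the product / catalyst intermediate B / substrate)
3. the largest of these amounts at the end, in percent of the substrate charged, Sunday's
4. the largest of these amounts at the end, in percent of the substrate charged, Wednesday's

**Counting turnovers.** Sunday's substrate charge amounts to 66.7 turnovers per catalyst charged. At the full charges, a free catalyst waits 0.661 h for substrate, against 0.0306 h for reagent and 0.0538 h for the release of target. Free catalyst is therefore the resting state, holding 88.7% of the round's time. So the substrate falls first-order in the area under the free-catalyst curve.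

**The exposure count.** Released catalyst follows first-order growth with the precatalyst half-life of 1.7 d. Counting released catalyst as free overstates it by the bound share. The area then equals the whole charge held for 6.0 d less a lag of 54.2 h. Sunday's flask has 2.04 as its exposure count, the first step's rate constant times the area under the free-catalyst curve. The substrate left is the exponential of minus this count, 13.0% for Sunday's flask. Wednesday's flask has the same lag, so its count scales with the charge to 2.65, leaving 7.09%.

**Target or isomer.** Isomerisation runs on the same free catalyst, so the same count serves it. Its approach to equilibrium, forward and back together, has the constant 80.7 L mol⁻¹ h⁻¹, which is 1.07 times the first step's. Against the count, substrate, target and isomer form consecutive first-order steps, ending with a third as target. Solving them gives Sunday's flask 45.5% target and 41.4% isomer. Wednesday's flask gets 42.4% target and 50.5% isomer.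

The forecast names target at 45.7% for Sunday's flask and isomer of the product at 49% for Wednesday's, the same leaders with amounts that differ from this reckoning, on the ground that “Sunday stops just before the crossover”.

**What stands.** At the end, Sunday's flask holds most as target, at 46.0%. Wednesday's flask holds most as isomer of the product, at 48.9%. In Sunday's flask the substrate's half-life by the first step reads 2.0 d at 2.80 d, beside the precatalyst's 1.7 d. Sunday's 14.6% of substrate reads back as an exposure count of 1.92, below the reckoned 2.04. The neighbour with the same charges read at 10 d has a reckoned count of 4.12, which leaves 1.63% of substrate. That neighbour holds most as isomer of the product, and its substrate stands at 1.86%.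

Its constants stand for no real mixture, and the outcome is calculated.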